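## Retrosynthetic overview
- Last step: remove the 4'-O-MOM group from the protected flavanone to reveal the target (S)-flavanone.
- The only ring formed is the pyranone C-ring. Its O1–C2 bond and the C2 stereocentre come from a catalytic, enantioselective intramolecular oxa-Michael addition of a 2'-hydroxychalcone.
- The chalcone comes from a Claisen–Schmidt condensation of a 3-prenylated 2',6'-dihydroxy-4'-methoxyacetophenone with 4-(MOM-oxy)benzaldehyde.
- The prenylated acetophenone comes from C-prenylation of the commercial, mirror-symmetric 2',6'-dihydroxy-4'-methoxyacetophenone. Its symmetry makes the two ortho carbons equivalent, so there is no regiochemistry problem at this step.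

**Assumptions**
- 4-(Methoxymethoxy)benzaldehyde is treated as a purchasable reagent.
- In the chalcone, the carbonyl chelates the OH next to the prenyl group, leaving the unhindered 6'-OH as the nucleophile. That gives the 6-prenyl-5-OH flavanone, with any 8-prenyl isomer removed by chromatography.
- The catalyst series (quinine- or quinidine-derived) that gives the (S) product is confirmed by a small screen.

The target SMILES has O > aryl > CH2 > H at C2, which is (S). The MOM-protected intermediate **7** uses the same SMILES pattern, so its configuration is also (S).

## Route

**Step 1**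
Reactants: **1** 2',6'-dihydroxy-4'-methoxyacetophenone; **2** prenyl bromide (1-bromo-3-methylbut-2-ene)
Product: **3** 1-[2,6-dihydroxy-4-methoxy-3-(3-methylbut-2-en-1-yl)phenyl]ethan-1-one
Conditions: **2** (1.05 equiv), KOH (2.2 equiv), MeOH/H2O, 0 °C → rt, 12 h
Reagents that add atoms: prenyl bromide, CC(C)=CCBr
Why: A hydrogen-bonded phenoxide in a protic solvent is alkylated on carbon, ortho to OH, rather than on oxygen. This is a phenoxide C-alkylation (SN2). Because **1** is symmetric, either ortho carbon gives the same product, and about one equivalent of prenyl bromide limits diprenylation. No stereocentre is formed.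

**Step 2**
Reactants: **3** prenylated acetophenone; **4** 4-(methoxymethoxy)benzaldehyde
Product: **5** (E)-1-[2,6-dihydroxy-4-methoxy-3-prenylphenyl]-3-[4-(methoxymethoxy)phenyl]prop-2-en-1-one
Conditions: 50% aq. KOH, EtOH, rt, 2–3 d
Reagents that add atoms: none
Why: Claisen–Schmidt condensation, in which the methyl ketone enolate adds to the aldehyde and the aldol dehydrates to the conjugated E-enone. The MOM ether, aryl methyl ether and prenyl alkene are stable to base. No stereocentre is formed, and the alkene is E.

**Step 3**
Reactants: **5** chalcone; **6** quinine- or quinidine-derived 9-epi-amino thiourea bifunctional catalyst (series chosen for the C2 configuration)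
Product: **7** (S)-5-hydroxy-2-[4-(methoxymethoxy)phenyl]-7-methoxy-6-prenylchroman-4-one
Conditions: **6** (20 mol %), CH2Cl2 (0.05 M), 25 °C, 3 d
Reagents that add atoms: none (**6** is a catalyst and is not incorporated)
Why: This is an enantioselective intramolecular oxa-Michael addition. The thiourea N–H groups bind the enone carbonyl, and the tertiary amine deprotonates the free, unhindered 6'-OH. The phenoxide then attacks one face of the β-carbon, setting C2 as (S). The ring closure is driven downhill to the flavanone, and the chelated 5-OH stays intact.

**Step 4**
Reactants: **7** MOM-protected flavanone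
Product: **8** (S)-5,4'-dihydroxy-7-methoxy-6-prenylflavanone
Conditions: cat. conc. HCl, MeOH/THF, 40 °C, 4 h
Reagents that add atoms: none (the MOM group leaves as CH2(OMe)2)
Why: Acid-catalysed cleavage of the aryl MOM acetal. Conditions this mild leave the H-bonded 5-OH, the prenyl group and the C2 stereocentre untouched, because C2 epimerises only through base-mediated ring opening.

## Compound list
1 | 2',6'-dihydroxy-4'-methoxyacetophenone | COc1cc(O)c(C(C)=O)c(O)c1 | starting material
2 | prenyl bromide | CC(C)=CCBr | starting material
3 | 1-[2,6-dihydroxy-4-methoxy-3-prenylphenyl]ethanone | CC(=O)c1c(O)cc(OC)c(CC=C(C)C)c1O | intermediate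
4 | 4-(methoxymethoxy)benzaldehyde | COCOc1ccc(C=O)cc1 | starting material
5 | (E)-2',6'-dihydroxy-4'-methoxy-3'-prenyl-4-(MOM-oxy)chalcone | COCOc1ccc(/C=C/C(=O)c2c(O)cc(OC)c(CC=C(C)C)c2O)cc1 | intermediate
6 | 9-epi-amino-9-deoxyquinine or 9-epi-amino-9-deoxyquinidine 3,5-bis(CF3)phenyl thiourea (organocatalyst, not incorporated; configuration not encoded in the SMILES) | COc1ccc2nccc(C(C3CC4CCN3CC4C=C)NC(=S)Nc3cc(C(F)(F)F)cc(C(F)(F)F)c3)c2c1 | starting material
7 | (S)-5-hydroxy-2-[4-(MOM-oxy)phenyl]-7-methoxy-6-prenylchroman-4-one | COc1cc2c(c(O)c1CC=C(C)C)C(=O)C[C@@H](c1ccc(OCOC)cc1)O2 | intermediate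
8 | (S)-5,4'-dihydroxy-7-methoxy-6-prenylflavanone | COc1cc2c(c(O)c1CC=C(C)C)C(=O)C[C@@H](c1ccc(O)cc1)O2 | target

## Totals
Total steps: 4. Longest linear sequence: 4 steps.

## Three steps most likely to fail
1. **Step 3 (ee and regiochemistry).** Reversible oxa-Michael addition can erode ee, and some 8-prenyl isomer may form.
   - Fallback: build the 5-hydroxy-6-prenyl-7-methoxychromone and add 4-(MOM-oxy)phenylboronic acid by chiral Rh- or Pd-catalysed asymmetric 1,4-addition. This sets C2 by conjugate addition to a preformed ring instead of by ring closure.
   - Alternative: cyclise racemically (NaOAc, EtOH, reflux) and resolve **7** by preparative chiral-phase SFC or HPLC.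
2. **Step 1 (C- vs O-prenylation and diprenylation).** Yields are modest.
   - Fallback: iodinate **1** with NIS, then couple the aryl iodide with a prenyl-boron reagent by Suzuki–Miyaura coupling. This installs the prenyl group by cross-coupling instead of alkylation.
3. **Step 2 (Claisen–Schmidt).** The doubly phenolate-deactivated ketone gives sluggish, low-yielding condensation.
   - Fallback: protect both phenols of **3** as MOM ethers and run the aldol with **4** under LDA or NaOH/EtOH. Then remove all the MOM groups with HCl/MeOH to give the free 2',6',4-trihydroxychalcone for the oxa-Michael cyclisation. Step 4 is then not needed, but the free 4-OH makes the enone less electrophilic, so a longer reaction time or higher catalyst loading may be needed.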